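**Strategy**

The cyclohexane ring (C3–C8 of the 1-oxaspiro[2.5]octane core) is cut into a C4–C7 diene and a C3=C8 dienophile. A catalytic enantioselective Diels–Alder reaction joins a 2-silyloxydiene, whose tetrasubstituted terminus C4 carries methyl and a linear silylethynyl group (a masked acetyl), to the ketone-conjugated π-bond of a 1,3-diacylallene, forming C3–C4 and C7–C8 at once. It exploits the two quaternary carbons C4 and C8 that flank spiro carbon C3: both are set in one event, while the untouched allene π-bond emerges as the exocyclic enoate that becomes the glycidic ester and the enol ether at C5 becomes the handle for the hydroxyethyl arm. The pyranone is attached last by aldol condensation.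

Key step: step 6

Remark (atom labels): the target's numbering (O1, C2, spiro C3, C4 bearing CH3 and the enoyl group, C5 bearing the hydroxyethyl group, C6, C7, C8 bearing CH3 and 3-furoyl) is used in the prose for all intermediates; changes of the C3/C4 descriptors along the route are CIP priority changes, not inversions.
Remark (assumption): the sense of induction of the oxazaborolidinium catalyst in step 6 is assigned by analogy with α-substituted enones; if the antipode is favoured, the (R)-catalyst is used.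
Remark: lithio species, enolates and ylides made from a reactant by the base in the Conditions line are treated as activated forms of that reactant.

**Step 1**
Reactants: 1 but-1-yn-1-yl(trimethyl)silane; 2 acrolein
Product: 3 4-methyl-6-(trimethylsilyl)hex-1-en-5-yn-3-ol (racemic diastereomer mixture)
Conditions: t-BuLi, THF, −78 °C; Ti(OiPr)4, −78 °C; then 2, −78 °C; 1 M HCl
Reagents that add atoms: none
Why: Propargylic lithiation and transmetalation should give an allenyltitanium species that adds to the aldehyde by SE2' (carbonyl propargylation) to give the homopropargylic alcohol; its two stereocentres are erased in steps 2 and 3.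

**Step 2**
Reactants: 3 4-methyl-6-(trimethylsilyl)hex-1-en-5-yn-3-ol
Product: 4 4-methyl-6-(trimethylsilyl)hex-1-en-5-yn-3-one (racemic)
Conditions: Dess–Martin periodinane, CH2Cl2, 0 °C → rt
Reagents that add atoms: none
Why: Dess–Martin oxidation is neutral, so the β,γ-alkynyl vinyl ketone should not isomerise to the allenyl ketone.

**Step 3**
Reactants: 4 4-methyl-6-(trimethylsilyl)hex-1-en-5-yn-3-one
Product: 5 (E)-tert-butyl{[4-methyl-6-(trimethylsilyl)hexa-1,3-dien-5-yn-3-yl]oxy}dimethylsilane (alkynyl group cis to the vinyl group, CH3 cis to OTBS)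
Conditions: TBSOTf, Et3N, CH2Cl2, −78 → 0 °C
Reagents that add atoms: tert-butyldimethylsilyl triflate, CC(C)(C)[Si](C)(C)OS(=O)(=O)C(F)(F)F
Why: Soft enolisation/O-silylation can only occur toward the propargylic α-carbon, and the isomer with the rod-like alkynyl group next to the vinyl group and CH3 next to OTBS should be favoured because it minimises A(1,3) strain.

**Step 4**
Reactants: 6 ethyltriphenylphosphonium bromide; 7 furan-3-carbonyl chloride
Product: 8 1-(furan-3-yl)-2-(triphenyl-λ5-phosphanylidene)propan-1-one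
Conditions: 6 (2 equiv), n-BuLi (2 equiv), THF, 0 °C; then 7, −78 °C → rt
Reagents that add atoms: none
Why: C-acylation of the ethylidene ylide followed by transylidation with the second equivalent of ylide should give the stabilised acyl ylide.

**Step 5**
Reactants: 8 1-(furan-3-yl)-2-(triphenyl-λ5-phosphanylidene)propan-1-one; 9 methyl 3-chloro-3-oxopropanoate
Product: 11 methyl 5-(furan-3-yl)-4-methyl-5-oxopenta-2,3-dienoate (racemic allene), via (methoxycarbonyl)ketene 10 (not isolated)
Conditions: Et3N, CH2Cl2, 0 °C → rt, slow addition of 9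
Reagents that add atoms: none
Why: Dehydrochlorination gives the ketene, and Wittig olefination of its C=O by the acyl ylide (ketene–Wittig allene synthesis) should give the 1,3-diacylallene.

**Step 6**
Reactants: 5 (E)-silyloxydienyne; 11 racemic allene (2.2 equiv)
Product: 13 methyl (2E)-2-[(2R,6R)-6-(furan-3-carbonyl)-2,6-dimethyl-3-oxo-2-[(trimethylsilyl)ethynyl]cyclohexylidene]acetate (CO2Me cis to the furoyl-bearing carbon), via silyl enol ether adduct 12 (not isolated)
Conditions: (S)-1-(o-tolyl)-3,3-diphenyltetrahydro-1H,3H-pyrrolo[1,2-c][1,3,2]oxazaborole·HNTf2 (20 mol %), CH2Cl2, −78 → −20 °C; then 1 M HCl, THF, 0 °C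
Reagents that add atoms: none
Why: The boron Lewis acid binds the furyl ketone of 11 and the diene adds in an asynchronous concerted [4+2] (Diels–Alder; in the limit a Mukaiyama–Michael/Michael sequence to the same adduct) across the ketone-conjugated π-bond, diene terminus C4 bonding to the allene central carbon C3 and C7 to C8; the closest known reactions are Diels–Alder additions of 2-silyloxydienes to allenoates and allenyl ketones and oxazaborolidinium-catalysed enantioselective Diels–Alder reactions of α-substituted enones. The cyclohexene ring C3–C8 is closed by intermolecular suprafacial [4+2] cycloaddition. C8 is set by the allene π-face that is attacked, which must be the face anti to the CO2Me group on the distal allene carbon; the catalyst-preferred face therefore selects one enantiomer of racemic 11 (kinetic resolution, hence the excess), and the same anti approach leaves CO2Me cis to C8 in the exocyclic enoate. C4 is set relative to C8 by the furoyl-endo transition state together with the diene geometry (CH3 outside, rod-like alkynyl inside), which places 4-CH3 cis to the furoyl group. The step needs site selectivity (enone over enoate π-bond, secured by the more Lewis-basic ketone and its lower LUMO), regioselectivity (the 2-OTBS group makes C4 the nucleophilic terminus, and the hindered C4 meets the unhindered sp carbon C3) and facial selectivity (catalyst); acidic work-up then unmasks the C5 ketone.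

**Step 7**
Reactants: 13 cyclohexylidene acetate
Product: 14 methyl (2S,3R,4S,8R)-8-(furan-3-carbonyl)-4,8-dimethyl-5-oxo-4-[(trimethylsilyl)ethynyl]-1-oxaspiro[2.5]octane-2-carboxylate
Conditions: t-BuOOH (anhydrous), n-BuLi, THF, −78 → 0 °C; H2O
Reagents that add atoms: tert-butyl hydroperoxide, CC(C)(C)OO
Why: Weitz–Scheffer nucleophilic epoxidation with lithium tert-butyl peroxide should add to C3 from the ring face opposite the axial 8-CH3 and 4-alkynyl groups and close on the O–O bond with retention of the enoate geometry, setting C2 and C3, while the furan and the ketones are inert to the peroxide anion.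

**Step 8**
Reactants: 14 epoxy ketone
Product: 15 methyl (2S,3S,4S,8R)-8-(furan-3-carbonyl)-4,8-dimethyl-5-(trifluoromethanesulfonyloxy)-4-[(trimethylsilyl)ethynyl]-1-oxaspiro[2.5]oct-5-ene-2-carboxylate
Conditions: KHMDS, THF, −78 °C; PhNTf2
Reagents that add atoms: N-phenylbis(trifluoromethanesulfonimide), O=S(=O)(N(c1ccccc1)S(=O)(=O)C(F)(F)F)C(F)(F)F
Why: The C5 ketone can enolise only toward C6 (C4 is quaternary, the furyl ketone has no α-hydrogen), so enolate O-triflation should give a single alkenyl triflate.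

**Step 9**
Reactants: 15 alkenyl triflate
Product: 17 methyl (2S,3S,4S,8R)-5-acetyl-8-(furan-3-carbonyl)-4,8-dimethyl-4-[(trimethylsilyl)ethynyl]-1-oxaspiro[2.5]oct-5-ene-2-carboxylate, via 1-ethoxyvinyl diene 16 (not isolated)
Conditions: tributyl(1-ethoxyvinyl)stannane, Pd(PPh3)4 (5 mol %), LiCl, THF, 65 °C; then 1 M HCl, THF, 0 °C
Reagents that add atoms: tributyl(1-ethoxyvinyl)stannane, CCCC[Sn](CCCC)(CCCC)C(=C)OCC; water, O
Why: Stille coupling of the alkenyl triflate with the acetyl-anion equivalent and hydrolysis of the enol ether should give the methyl enone; the epoxide is not allylic and should survive zerovalent palladium.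

**Step 10**
Reactants: 17 methyl enone
Product: 18 methyl (2S,3S,4S,8R)-8-(furan-3-carbonyl)-5-[(1R)-1-hydroxyethyl]-4,8-dimethyl-4-[(trimethylsilyl)ethynyl]-1-oxaspiro[2.5]oct-5-ene-2-carboxylate
Conditions: (S)-2-methyl-CBS-oxazaborolidine (0.5 equiv), catecholborane, toluene, −78 °C; MeOH, aq. NaHCO3
Reagents that add atoms: none
Why: Corey–Bakshi–Shibata reduction with the (S)-catalyst should give the (R)-carbinol by reagent control (alkenyl large, methyl small, as for aryl methyl ketones), the tert-alkyl furyl ketone being far more hindered.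

**Step 11**
Reactants: 18 allylic alcohol
Product: 19 methyl (2S,3S,4S,5S,8R)-8-(furan-3-carbonyl)-5-[(1R)-1-hydroxyethyl]-4,8-dimethyl-4-[(trimethylsilyl)ethynyl]-1-oxaspiro[2.5]octane-2-carboxylate
Conditions: [Ir(cod)(PCy3)(py)]PF6 (5 mol %), H2 (1 atm), CH2Cl2, 0 °C
Reagents that add atoms: none
Why: Hydroxyl-directed hydrogenation: A(1,2) strain turns the carbinol hydrogen toward C4, so the (R)-hydroxyl lies on the face of the small 4-alkynyl group and should deliver H2 to C5 from that face (5S); the silyl-capped alkyne on a quaternary carbon should be too hindered to bind iridium.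

**Step 12**
Reactants: 19 saturated alcohol
Product: 20 methyl (2S,3S,4S,5S,8R)-5-[(1R)-1-(tert-butyldimethylsilyloxy)ethyl]-8-(furan-3-carbonyl)-4,8-dimethyl-4-[(trimethylsilyl)ethynyl]-1-oxaspiro[2.5]octane-2-carboxylate
Conditions: TBSOTf, 2,6-lutidine, CH2Cl2, −78 °C
Reagents that add atoms: tert-butyldimethylsilyl triflate, CC(C)(C)[Si](C)(C)OS(=O)(=O)C(F)(F)F
Why: Silyl protection prevents lactol formation with the future C4 acetyl group and interference in the aldol and dehydration steps.

**Step 13**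
Reactants: 20 silyl ether
Product: 22 methyl (2S,3R,4R,5S,8R)-4-acetyl-5-[(1R)-1-(tert-butyldimethylsilyloxy)ethyl]-8-(furan-3-carbonyl)-4,8-dimethyl-1-oxaspiro[2.5]octane-2-carboxylate, via terminal alkyne 21 (not isolated)
Conditions: K2CO3 (cat.), MeOH, rt; then AcOH to neutral, Ph3PAuNTf2 (5 mol %), H2O, 40 °C
Reagents that add atoms: water, O
Why: Methanolysis of the C–Si bond and gold-catalysed Markovnikov hydration of the terminal alkyne should unmask the methyl ketone under near-neutral conditions that spare the epoxide and silyl ether.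

**Step 14**
Reactants: 23 2-acetylfuran
Product: 24 2-(furan-2-yl)propan-2-ol
Conditions: MeMgBr, THF, 0 °C; H2O
Reagents that add atoms: methylmagnesium bromide, C[Mg]Br
Why: Grignard addition to the ketone.

**Step 15**
Reactants: 24 2-(furan-2-yl)propan-2-ol
Product: 26 6,6-dimethyl-2H-pyran-2,5(6H)-dione, via pyranone lactol 25 (not isolated)
Conditions: mCPBA, CH2Cl2, 0 °C; then Dess–Martin periodinane, rt
Reagents that add atoms: 3-chloroperbenzoic acid, O=C(OO)c1cccc(Cl)c1
Why: Achmatowicz oxidative ring expansion of the furyl carbinol gives the 6-hydroxypyranone, and oxidation of the lactol should give the ene-dione lactone.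

**Step 16**
Reactants: 22 methyl ketone; 26 6,6-dimethyl-2H-pyran-2,5(6H)-dione
Product: 27 methyl (2S,3R,4R,5S,8R)-5-[(1R)-1-(tert-butyldimethylsilyloxy)ethyl]-8-(furan-3-carbonyl)-4-[2-(3-hydroxy-2,2-dimethyl-6-oxo-3,6-dihydro-2H-pyran-3-yl)acetyl]-4,8-dimethyl-1-oxaspiro[2.5]octane-2-carboxylate (both carbinol epimers)
Conditions: LDA, THF, −78 °C; then 26, −78 °C; AcOH
Reagents that add atoms: none
Why: The methyl group is the only enolisable position of 22, and its lithium enolate should add 1,2 to the ketone of 26 at low temperature (aldol addition); the new carbinol centre is removed in step 17.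

**Step 17**
Reactants: 27 aldol adduct
Product: 28 methyl (2S,3R,4R,5S,8R)-5-[(1R)-1-(tert-butyldimethylsilyloxy)ethyl]-4-[(2E)-2-(2,2-dimethyl-6-oxo-2H-pyran-3(6H)-ylidene)acetyl]-8-(furan-3-carbonyl)-4,8-dimethyl-1-oxaspiro[2.5]octane-2-carboxylate
Conditions: methyl N-(triethylammoniosulfonyl)carbamate (Burgess reagent), benzene, 50 °C
Reagents that add atoms: none
Why: Burgess dehydration can only eliminate toward the ketone α-CH2, and the (E)-enone (acyl anti to the CMe2 group) should be the thermodynamically preferred isomer.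

**Step 18**
Reactants: 28 silyl ether of the target
Product: 29 methyl (2S,3R,4R,5S,8R)-4-[(2E)-2-(2,2-dimethyl-6-oxo-2H-pyran-3(6H)-ylidene)acetyl]-8-(furan-3-carbonyl)-5-[(1R)-1-hydroxyethyl]-4,8-dimethyl-1-oxaspiro[2.5]octane-2-carboxylate (CNP0293135.1)
Conditions: HF·pyridine, pyridine, THF, 0 °C → rt
Reagents that add atoms: none
Why: Buffered fluoride cleavage of the silyl ether should spare the glycidic ester, furan and dienone lactone.

**Compound list**

1 | but-1-yn-1-yl(trimethyl)silane | CCC#C[Si](C)(C)C | starting material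
2 | acrolein | C=CC=O | starting material
3 | 4-methyl-6-(trimethylsilyl)hex-1-en-5-yn-3-ol | C=CC(O)C(C)C#C[Si](C)(C)C | intermediate
4 | 4-methyl-6-(trimethylsilyl)hex-1-en-5-yn-3-one | C=CC(=O)C(C)C#C[Si](C)(C)C | intermediate
5 | (E)-tert-butyl{[4-methyl-6-(trimethylsilyl)hexa-1,3-dien-5-yn-3-yl]oxy}dimethylsilane | C=C/C(O[Si](C)(C)C(C)(C)C)=C(C)\C#C[Si](C)(C)C | intermediate
6 | ethyltriphenylphosphonium bromide | CC[P+](c1ccccc1)(c1ccccc1)c1ccccc1.[Br-] | starting material
7 | furan-3-carbonyl chloride | O=C(Cl)c1ccoc1 | starting material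
8 | 1-(furan-3-yl)-2-(triphenyl-λ5-phosphanylidene)propan-1-one | CC(=P(c1ccccc1)(c1ccccc1)c1ccccc1)C(=O)c1ccoc1 | intermediate
9 | methyl 3-chloro-3-oxopropanoate | COC(=O)CC(=O)Cl | starting material
10 | methyl 3-oxoprop-2-enoate, (methoxycarbonyl)ketene | COC(=O)C=C=O | intermediate (not isolated)
11 | methyl 5-(furan-3-yl)-4-methyl-5-oxopenta-2,3-dienoate (racemic) | COC(=O)C=C=C(C)C(=O)c1ccoc1 | intermediate
12 | methyl (2Z)-2-[(2R,6R)-3-(tert-butyldimethylsilyloxy)-6-(furan-3-carbonyl)-2,6-dimethyl-2-[(trimethylsilyl)ethynyl]cyclohex-3-en-1-ylidene]acetate | COC(=O)/C=C1\[C@](C)(C(=O)c2ccoc2)CC=C(O[Si](C)(C)C(C)(C)C)[C@@]1(C)C#C[Si](C)(C)C | intermediate (not isolated)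
13 | methyl (2E)-2-[(2R,6R)-6-(furan-3-carbonyl)-2,6-dimethyl-3-oxo-2-[(trimethylsilyl)ethynyl]cyclohexylidene]acetate | COC(=O)/C=C1\[C@](C)(C(=O)c2ccoc2)CCC(=O)[C@@]1(C)C#C[Si](C)(C)C | intermediate
14 | methyl (2S,3R,4S,8R)-8-(furan-3-carbonyl)-4,8-dimethyl-5-oxo-4-[(trimethylsilyl)ethynyl]-1-oxaspiro[2.5]octane-2-carboxylate | COC(=O)[C@H]1O[C@@]12[C@](C)(C(=O)c1ccoc1)CCC(=O)[C@@]2(C)C#C[Si](C)(C)C | intermediate
15 | methyl (2S,3S,4S,8R)-8-(furan-3-carbonyl)-4,8-dimethyl-5-(trifluoromethanesulfonyloxy)-4-[(trimethylsilyl)ethynyl]-1-oxaspiro[2.5]oct-5-ene-2-carboxylate | COC(=O)[C@H]1O[C@@]12[C@](C)(C(=O)c1ccoc1)CC=C(OS(=O)(=O)C(F)(F)F)[C@@]2(C)C#C[Si](C)(C)C | intermediate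
16 | methyl (2S,3S,4S,8R)-5-(1-ethoxyethenyl)-8-(furan-3-carbonyl)-4,8-dimethyl-4-[(trimethylsilyl)ethynyl]-1-oxaspiro[2.5]oct-5-ene-2-carboxylate | COC(=O)[C@H]1O[C@@]12[C@](C)(C(=O)c1ccoc1)CC=C(C(=C)OCC)[C@@]2(C)C#C[Si](C)(C)C | intermediate (not isolated)
17 | methyl (2S,3S,4S,8R)-5-acetyl-8-(furan-3-carbonyl)-4,8-dimethyl-4-[(trimethylsilyl)ethynyl]-1-oxaspiro[2.5]oct-5-ene-2-carboxylate | COC(=O)[C@H]1O[C@@]12[C@](C)(C(=O)c1ccoc1)CC=C(C(C)=O)[C@@]2(C)C#C[Si](C)(C)C | intermediate
18 | methyl (2S,3S,4S,8R)-8-(furan-3-carbonyl)-5-[(1R)-1-hydroxyethyl]-4,8-dimethyl-4-[(trimethylsilyl)ethynyl]-1-oxaspiro[2.5]oct-5-ene-2-carboxylate | COC(=O)[C@H]1O[C@@]12[C@](C)(C(=O)c1ccoc1)CC=C([C@@H](C)O)[C@@]2(C)C#C[Si](C)(C)C | intermediate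
19 | methyl (2S,3S,4S,5S,8R)-8-(furan-3-carbonyl)-5-[(1R)-1-hydroxyethyl]-4,8-dimethyl-4-[(trimethylsilyl)ethynyl]-1-oxaspiro[2.5]octane-2-carboxylate | COC(=O)[C@H]1O[C@@]12[C@](C)(C(=O)c1ccoc1)CC[C@H]([C@@H](C)O)[C@@]2(C)C#C[Si](C)(C)C | intermediate
20 | methyl (2S,3S,4S,5S,8R)-5-[(1R)-1-(tert-butyldimethylsilyloxy)ethyl]-8-(furan-3-carbonyl)-4,8-dimethyl-4-[(trimethylsilyl)ethynyl]-1-oxaspiro[2.5]octane-2-carboxylate | COC(=O)[C@H]1O[C@@]12[C@](C)(C(=O)c1ccoc1)CC[C@H]([C@@H](C)O[Si](C)(C)C(C)(C)C)[C@@]2(C)C#C[Si](C)(C)C | intermediate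
21 | methyl (2S,3S,4S,5S,8R)-5-[(1R)-1-(tert-butyldimethylsilyloxy)ethyl]-4-ethynyl-8-(furan-3-carbonyl)-4,8-dimethyl-1-oxaspiro[2.5]octane-2-carboxylate | COC(=O)[C@H]1O[C@@]12[C@](C)(C(=O)c1ccoc1)CC[C@H]([C@@H](C)O[Si](C)(C)C(C)(C)C)[C@@]2(C)C#C | intermediate (not isolated)
22 | methyl (2S,3R,4R,5S,8R)-4-acetyl-5-[(1R)-1-(tert-butyldimethylsilyloxy)ethyl]-8-(furan-3-carbonyl)-4,8-dimethyl-1-oxaspiro[2.5]octane-2-carboxylate | COC(=O)[C@H]1O[C@@]12[C@](C)(C(=O)c1ccoc1)CC[C@H]([C@@H](C)O[Si](C)(C)C(C)(C)C)[C@@]2(C)C(C)=O | intermediate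
23 | 2-acetylfuran | CC(=O)c1ccco1 | starting material
24 | 2-(furan-2-yl)propan-2-ol | CC(C)(O)c1ccco1 | intermediate
25 | 6-hydroxy-2,2-dimethyl-2H-pyran-3(6H)-one | CC1(C)OC(O)C=CC1=O | intermediate (not isolated)
26 | 6,6-dimethyl-2H-pyran-2,5(6H)-dione | CC1(C)OC(=O)C=CC1=O | intermediate
27 | methyl (2S,3R,4R,5S,8R)-5-[(1R)-1-(tert-butyldimethylsilyloxy)ethyl]-8-(furan-3-carbonyl)-4-[2-(3-hydroxy-2,2-dimethyl-6-oxo-3,6-dihydro-2H-pyran-3-yl)acetyl]-4,8-dimethyl-1-oxaspiro[2.5]octane-2-carboxylate | COC(=O)[C@H]1O[C@@]12[C@](C)(C(=O)c1ccoc1)CC[C@H]([C@@H](C)O[Si](C)(C)C(C)(C)C)[C@@]2(C)C(=O)CC1(O)C=CC(=O)OC1(C)C | intermediate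
28 | methyl (2S,3R,4R,5S,8R)-5-[(1R)-1-(tert-butyldimethylsilyloxy)ethyl]-4-[(2E)-2-(2,2-dimethyl-6-oxo-2H-pyran-3(6H)-ylidene)acetyl]-8-(furan-3-carbonyl)-4,8-dimethyl-1-oxaspiro[2.5]octane-2-carboxylate | COC(=O)[C@H]1O[C@@]12[C@](C)(C(=O)c1ccoc1)CC[C@H]([C@@H](C)O[Si](C)(C)C(C)(C)C)[C@@]2(C)C(=O)/C=C1\C=CC(=O)OC1(C)C | intermediate
29 | methyl (2S,3R,4R,5S,8R)-4-[(2E)-2-(2,2-dimethyl-6-oxo-2H-pyran-3(6H)-ylidene)acetyl]-8-(furan-3-carbonyl)-5-[(1R)-1-hydroxyethyl]-4,8-dimethyl-1-oxaspiro[2.5]octane-2-carboxylate | COC(=O)[C@H]1O[C@@]12[C@](C)(C(=O)c1ccoc1)CC[C@H]([C@@H](C)O)[C@@]2(C)C(=O)/C=C1\C=CC(=O)OC1(C)C | target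

**Totals and risks**

Total step count: 18. Longest linear sequence: 14 steps (steps 1–3, 6–13, 16–18).

Steps most likely to fail:

1. Step 6. The diene may add to the ester-conjugated allene π-bond instead of the ketone-conjugated one (or a stepwise pathway may close through the ester α-carbon), or the catalyst may discriminate the π-faces and allene enantiomers poorly. Fallback, setting out from 5 and 9: Wittig reaction of the ketene from 9 with commercial 2-(triphenyl-λ5-phosphanylidene)propanal (Et3N, CH2Cl2) should give methyl 4-methyl-5-oxopenta-2,3-dienoate F1, whose aldehyde is a far stronger activator and a better ligand for the oxazaborolidinium catalyst than the ester. Its Diels–Alder reaction with 5 under the step 6 catalyst, with NaHCO3 work-up to keep the enol ether, should give the formyl analogue of 12, F2. Addition of 3-furyllithium (3-bromofuran, n-BuLi, THF, −78 °C) to the aldehyde should give the furyl carbinol F3, and Dess–Martin oxidation returns to 12, which 1 M HCl converts to 13.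

2. Step 7. Conjugate addition of the peroxide anion to C3, which is flanked by two quaternary carbons, may be too slow, or rotation of the intermediate ester enolate may scramble the C2 configuration. Fallback, setting out from 13: stoichiometric osmylation from the open ring face (OsO4, TMEDA, CH2Cl2, −78 °C; aq. NaHSO3) should give the syn-diol F4. Trimethyl orthoacetate/PPTS and then acetyl bromide should open the cyclic orthoester at the secondary carbon with inversion to give the tertiary acetate/secondary bromide F5. K2CO3 in MeOH then cleaves the acetate and closes the oxirane with a second inversion, returning to 14 with the configuration of a direct syn epoxidation.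

3. Step 16. The enolate may add in conjugate fashion to the ene-dione, or the hindered tertiary aldolate may revert by retro-aldol cleavage. Fallback, setting out from 24 and 22: Achmatowicz oxidation of 24 with isolation of lactol 25 and acetalisation (MeOH, PPTS) should give 6-methoxy-2,2-dimethyl-2H-pyran-3(6H)-one F6, a simple enone that lithium enolates attack 1,2. Aldol addition of the enolate of 22 should give the carbinol F7 and dehydration as in step 17 the dienone acetal F8. Mild acid hydrolysis (PPTS, acetone/H2O) should give the lactol F9, and Dess–Martin oxidation of the lactol returns to 28.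

**Further compounds**

F1 | step 6 | methyl 4-methyl-5-oxopenta-2,3-dienoate (racemic) | COC(=O)C=C=C(C)C=O
F2 | step 6 | methyl (2Z)-2-[(2R,6R)-3-(tert-butyldimethylsilyloxy)-6-formyl-2,6-dimethyl-2-[(trimethylsilyl)ethynyl]cyclohex-3-en-1-ylidene]acetate | COC(=O)/C=C1\[C@](C)(C=O)CC=C(O[Si](C)(C)C(C)(C)C)[C@@]1(C)C#C[Si](C)(C)C
F3 | step 6 | furan-3-yl(hydroxy)methyl analogue of 12 (both carbinol epimers) | COC(=O)/C=C1\[C@](C)(C(O)c2ccoc2)CC=C(O[Si](C)(C)C(C)(C)C)[C@@]1(C)C#C[Si](C)(C)C
F4 | step 7 | syn-diol of 13: methyl 2-hydroxy-2-[6-(furan-3-carbonyl)-1-hydroxy-2,6-dimethyl-3-oxo-2-[(trimethylsilyl)ethynyl]cyclohexyl]acetate, both hydroxyls added from the face of the 4-methyl group | COC(=O)[C@@H](O)[C@@]1(O)[C@](C)(C(=O)c2ccoc2)CCC(=O)[C@@]1(C)C#C[Si](C)(C)C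
F5 | step 7 | methyl 2-bromo-2-[1-acetoxy-6-(furan-3-carbonyl)-2,6-dimethyl-3-oxo-2-[(trimethylsilyl)ethynyl]cyclohexyl]acetate, C2 inverted relative to F4 | COC(=O)[C@H](Br)[C@@]1(OC(C)=O)[C@](C)(C(=O)c2ccoc2)CCC(=O)[C@@]1(C)C#C[Si](C)(C)C
F6 | step 16 | 6-methoxy-2,2-dimethyl-2H-pyran-3(6H)-one | COC1C=CC(=O)C(C)(C)O1
F7 | step 16 | aldol adduct of 22 with F6 (6-methoxy analogue of 27 in place of the lactone carbonyl) | COC(=O)[C@H]1O[C@@]12[C@](C)(C(=O)c1ccoc1)CC[C@H]([C@@H](C)O[Si](C)(C)C(C)(C)C)[C@@]2(C)C(=O)CC1(O)C=CC(OC)OC1(C)C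
F8 | step 16 | (E)-dienone methyl acetal (6-methoxy analogue of 28) | COC(=O)[C@H]1O[C@@]12[C@](C)(C(=O)c1ccoc1)CC[C@H]([C@@H](C)O[Si](C)(C)C(C)(C)C)[C@@]2(C)C(=O)/C=C1\C=CC(OC)OC1(C)C
F9 | step 16 | (E)-dienone lactol (6-hydroxy analogue of 28) | COC(=O)[C@H]1O[C@@]12[C@](C)(C(=O)c1ccoc1)CC[C@H]([C@@H](C)O[Si](C)(C)C(C)(C)C)[C@@]2(C)C(=O)/C=C1\C=CC(O)OC1(C)C
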